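The numbers in the tables stem from a simulated flask on assumed constants; the scatter is artificial.

The target is the product to watch in a repeat, but what is asked is the share of its rival, the other capture product, in the two together, and in our reckoning that share follows a ratio of two concentrations rather than the charge of substrate.

- maple: substrate 0.10 M; first nucleophile 0.14 M; gas 17 mM (held); run made earlier
- flask: substrate 0.20 M; first nucleophile 0.140 M; gas 17 mM (held); time 30 min

- maple (time / min: other capture product / %, target / %): 0.833: 19.2, 4.3; 2.50: 45.2, 7.9; 4.00: 59.4, 8.7; 6.00: 69.5, 9.9; 10.0: 77.3, 10.1

(each reading ± 0.3 percentage points)

- the numbers in the tables scatter with a standard deviation of 0.3 percentage points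
- at the start none of the gas is in solution

1. share of other capture product in other capture product plus target at 2.5 s
2. share of other capture product in other capture product plus target at 1.0 min
3. share of other capture product in other capture product plus target at 30 min

Maple and the flask look nearly the same, with equal c(first nucleophile) and equal held gas, and the flask differs by holding twice the substrate. We read maple as one intermediate, made from substrate and taken either by dissolved gas or by first nucleophile. On that reading c(substrate) sets how fast intermediate appears, but it cancels from the ratio of the two captures, which leaves c(gas)/c(first nucleophile) to set the odds. Maple's last reading, at 10.0 min, stands at 77.3% against 10.1%, a ratio of 7.65. Multiplied by c(first nucleophile)/c(gas) at the charges, it gives 63.0, which we call the capture factor (an apparent selectivity factor): the product ratio per unit of c(gas)/c(first nucleophile), as read from maple.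

The flask's charges return odds of 7.65, so we expect an end share of 88.4%, and the two flasks should end alike. Earlier in the flask we expect a lower share, and as a figure for 1.0 min we borrow the 81.7% that maple shows at its first reading, 0.833 min, which is a reading from another flask and not a reckoning for this one. The time 2.5 s lies well before that reading, and no gas is in solution at the start, so we expect less in the flask there but commit to no figure.

The forecast gives 30%, 77% and 88%, holding that in the flask “gas is starved harder”, and its middle figure stands below ours.

The flask gives 60.1% at 2.5 s, 82.5% at 1.0 min and 88.8% at 30 min, and it ran by these steps:

    substrate → intermediate (k = 0.00570 s⁻¹)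
    first nucleophile + intermediate → target (k = 42.0 M⁻¹ s⁻¹)
    second nucleophile + intermediate → other capture product (k = 1400 M⁻¹ s⁻¹)
    intermediate → solvolysis product (k = 0.310 s⁻¹)
    target ⇌ isomer of the product (K = 0.820, k = 0.0110 s⁻¹)
    gas ⇌ second nucleophile, rate k6*(csat - [second nucleophile]) (kL = 0.510 s⁻¹)

At 30.0 min the flask holds 10.1% of target beside 8.30% of its isomer, and the relaxation half-life of that pair, 0.473 min, is short against the run of 30 min. The capture factor counts target without its isomer, and its odds of 7.65 stand against 7.93 in the flask. For the neighbour charged with 0.35 M of first nucleophile, the factor gives odds of 3.06, a share of 75.4%, and that neighbour ends at 75.7%.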